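**Plan**
1. Retrosynthesis: after O-deprotection, the C3–O and C4–H bonds are traced back to an enol acetate (C3=C4). The oxolane is then cut at O1–C5 and C2–C3, giving methyl glycolate and a (Z)-2-aryl-4-silyloxybut-2-enoate. The enoate is cut at the C4–aryl bond (Suzuki) and at C5–C1' (alkynylation of O-benzylvanillin with methyl propiolate).
2. Enabling feature: O1–C2H2–C3(OH) is a glycolate (O–CH2–C=O) in reduced form, and C3–C4(aryl)–C5 is the carbonyl, α- and β-carbon of a 2-aryl enoate. The ring is therefore a reduced cyclic β-alkoxy ketone, open to an oxa-Michael/Dieckmann annulation in which the C4 aryl group steers the direction of the Dieckmann step.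
3. Forward: the carbinol chain is built first (steps 1–4) and the oxolane ring is closed in one operation (step 5). The helper ester is then removed (step 6), followed by enol acetate formation, cis-hydrogenation and deprotection (steps 7–10).
4. Stereochemistry: C1' is set by catalysis (step 1), C5 by 1,2-induction from C1' in step 5, and C3 and C4 together by one hydrogenation anti to the C5 substituent (step 8).

Key step: step 5

Remark: ring atoms carry the oxolane numbering of the target (O1, C2H2, C3–O, C4–aryl, C5–side chain, C1' = carbinol carbon); ArBn = 4-(benzyloxy)-3-methoxyphenyl, TBS = tert-butyldimethylsilyl.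
Assumption: the ProPhenol antipode that gives the (R)-carbinol is used (taken here as (S,S)-ProPhenol); the sense is confirmed on 3 by Mosher ester analysis before going on, and the other antipode is used if needed.

**Step 1**
Reactants: 1 4-(benzyloxy)-3-methoxybenzaldehyde; 2 methyl propiolate
Product: 3 methyl (4R)-4-ArBn-4-hydroxybut-2-ynoate
Conditions: Me2Zn (3 equiv), (S,S)-ProPhenol (10 mol%), Ph3P=O (20 mol%), toluene, 0 °C to rt; aq NH4Cl
Reagents that add atoms: none
Why: Zinc alkynylide addition to an aldehyde under dinuclear zinc–ProPhenol catalysis (catalytic asymmetric alkynylation), in which the chiral catalyst pocket selects the aldehyde face and sets the (R)-carbinol, the only stereocenter of the route made by a catalyst.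

**Step 2**
Reactants: 3 methyl (4R)-4-ArBn-4-hydroxybut-2-ynoate
Product: 4 methyl (4R)-4-ArBn-4-(TBS-oxy)but-2-ynoate
Conditions: TBSCl (1.3 equiv), imidazole (2.5 equiv), DMF, rt
Reagents that add atoms: tert-butyldimethylsilyl chloride CC(C)(C)[Si](C)(C)Cl
Why: Imidazole-promoted silylation of a secondary alcohol, which blocks the hydroxyl against lactonization and base in later steps and installs the bulky C–OSi bond that directs step 5.

**Step 3**
Reactants: 4 methyl (4R)-4-ArBn-4-(TBS-oxy)but-2-ynoate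
Product: 6 methyl (2E,4S)-4-ArBn-4-(TBS-oxy)-2-iodobut-2-enoate, via α-stannyl enoate 5 (not isolated)
Conditions: Bu3SnH (1.1 equiv), Pd(PPh3)4 (2 mol%), THF, 0 °C to rt; then I2 (1.2 equiv), 0 °C; aq Na2S2O3, aq KF
Reagents that add atoms: tributylstannane CCCC[SnH](CCCC)CCCC (tin stays only in 5); iodine II
Why: Palladium-catalysed syn-hydrostannation of an ynoate delivers hydride to the β-carbon and tin to the carbon next to the ester, and iododestannylation then replaces tin with retention, so the carbinol carbon ends cis to the ester (the 4S descriptor reflects only a change of CIP priorities).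

**Step 4**
Reactants: 6 methyl (2E,4S)-4-ArBn-4-(TBS-oxy)-2-iodobut-2-enoate; 7 [4-(benzyloxy)-3-methoxyphenyl]boronic acid
Product: 8 methyl (2Z,4S)-2,4-bis(ArBn)-4-(TBS-oxy)but-2-enoate
Conditions: Pd(PPh3)4 (5 mol%), K3PO4 (3 equiv), 1,4-dioxane/H2O (9:1), 60 °C
Reagents that add atoms: none
Why: Suzuki–Miyaura coupling of a vinyl iodide with an arylboronic acid proceeds with retention of alkene geometry and introduces the future C4 aryl group.

**Step 5**
Reactants: 8 methyl (2Z,4S)-2,4-bis(ArBn)-4-(TBS-oxy)but-2-enoate; 9 methyl glycolate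
Product: 11 methyl (5S)-4-ArBn-5-[(R)-ArBn(TBS-oxy)methyl]-3-oxooxolane-2-carboxylate (C2/C4 epimer mixture), via oxa-Michael adduct 10 (not isolated)
Conditions: 9 (1.3 equiv), NaH (2.2 equiv), THF, 0 °C, then 45 °C; AcOH, −20 °C; aq NH4Cl
Reagents that add atoms: none
Why: Sodium methyl glycolate adds through oxygen to the β-carbon of enoate 8 (oxa-Michael), the arylacetate enolate so formed is protonated, and the glycolate CH2 of adduct 10 is then deprotonated and attacks the original enoate ester carbonyl (Dieckmann condensation, loss of methoxide), so the O1–C5 and C2–C3 bonds of the oxolane form in one flask and the product is drained as its sodium β-keto ester enolate. The closest known reaction type is the oxa-Michael/Dieckmann annulation of glycolate esters with acrylates, crotonates and cinnamates to 3-oxo-oxolane carboxylates. The ring closes by 5-exo-trig attack of the ester enolate carbon on the ester carbonyl, the C–O bond having been made intermolecularly just before. C5 is set by 1,2-induction from the silyloxy carbinol: allylic 1,3-strain with the cis ester holds the carbinol C–H in the alkene plane and the alkoxide enters anti to the C–OSi bond (Felkin–Anh sense, as known for alkoxide and cuprate additions to γ-alkoxy enoates), which should give the 5,1'-anti (erythro) array of the target, while C2 and C4 are enolizable, form as mixtures and are fixed later. The selectivity needed is the direction of the Dieckmann step, and the C4 aryl group secures it: closure of the arylacetate enolate onto the glycolate ester would give a quaternary, non-enolizable β-keto ester that methoxide reopens, whereas 11 has an acidic C2–H and leaves the equilibria as its enolate. Conjugate addition must also outrun γ-deprotonation of 8, which the unhindered, weakly basic primary alkoxide and the low temperature of the addition stage should favour.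

**Step 6**
Reactants: 11 methyl (5S)-4-ArBn-5-[(R)-ArBn(TBS-oxy)methyl]-3-oxooxolane-2-carboxylate
Product: 12 (4R,5S)-4-ArBn-5-[(R)-ArBn(TBS-oxy)methyl]oxolan-3-one (4,5-trans)
Conditions: LiCl (3 equiv), DMSO/H2O (20:1), 130 °C
Reagents that add atoms: none
Why: Krapcho dealkoxycarbonylation (chloride attack on the methyl ester, loss of CO2 from the β-keto carboxylate, protonation of the enolate) removes the activating ester from C2, and C4 should settle as the more stable 4,5-trans epimer, which does not matter because C4 is made planar again in step 7.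

**Step 7**
Reactants: 12 (4R,5S)-4-ArBn-5-[(R)-ArBn(TBS-oxy)methyl]oxolan-3-one
Product: 13 (5S)-4-ArBn-5-[(R)-ArBn(TBS-oxy)methyl]-2,5-dihydrofuran-3-yl acetate
Conditions: KN(SiMe3)2 (1.1 equiv), THF, −78 °C; Ac2O (1.5 equiv), −78 to 0 °C
Reagents that add atoms: acetic anhydride CC(=O)OC(C)=O
Why: The benzylic C4–H is far more acidic than the C2 methylene, so the base should give the aryl-conjugated enolate regioselectively and hard O-acylation with acetic anhydride traps it as the enol acetate, erasing the C4 configuration.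

**Step 8**
Reactants: 13 (5S)-4-ArBn-5-[(R)-ArBn(TBS-oxy)methyl]-2,5-dihydrofuran-3-yl acetate
Product: 14 (3S,4R,5S)-4-(4-hydroxy-3-methoxyphenyl)-5-[(R)-(4-hydroxy-3-methoxyphenyl)(TBS-oxy)methyl]oxolan-3-yl acetate (all-cis)
Conditions: H2 (4 atm), 10% Pd/C, EtOAc, rt
Reagents that add atoms: none
Why: Heterogeneous syn-hydrogenation should add both hydrogens to the C3=C4 face opposite the large C5 substituent, which places the acetoxy and aryl groups cis to each other and cis to the C5 side chain (3S,4R), while the two benzyl ethers are hydrogenolysed in the same operation.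

**Step 9**
Reactants: 14 (3S,4R,5S)-4-(4-hydroxy-3-methoxyphenyl)-5-[(R)-(4-hydroxy-3-methoxyphenyl)(TBS-oxy)methyl]oxolan-3-yl acetate
Product: 15 (3S,4R,5S)-4-(4-hydroxy-3-methoxyphenyl)-5-[(R)-(4-hydroxy-3-methoxyphenyl)(TBS-oxy)methyl]oxolan-3-ol
Conditions: K2CO3 (3 equiv), MeOH, 0 °C to rt; aq NH4Cl
Reagents that add atoms: none
Why: Carbonate-mediated transesterification with methanol cleaves the secondary acetate without touching the silyl ether or any stereocenter.

**Step 10**
Reactants: 15 (3S,4R,5S)-4-(4-hydroxy-3-methoxyphenyl)-5-[(R)-(4-hydroxy-3-methoxyphenyl)(TBS-oxy)methyl]oxolan-3-ol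
Product: 16 (3S,4R,5S)-4-(4-hydroxy-3-methoxyphenyl)-5-[(R)-hydroxy(4-hydroxy-3-methoxyphenyl)methyl]oxolan-3-ol
Conditions: Bu4NF (1.5 equiv), AcOH (1.5 equiv), THF, 0 °C to rt
Reagents that add atoms: none
Why: Fluoride attacks silicon to release the benzylic alcohol, and the acetic acid buffer keeps the medium near neutral so that the p-hydroxybenzylic alcohol is not ionized toward a quinone methide.

**Compound list**
1 | 4-(benzyloxy)-3-methoxybenzaldehyde | O=Cc1ccc(OCc2ccccc2)c(OC)c1 | starting material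
2 | methyl propiolate | C#CC(=O)OC | starting material
3 | methyl (4R)-4-[4-(benzyloxy)-3-methoxyphenyl]-4-hydroxybut-2-ynoate | COC(=O)C#C[C@H](O)c1ccc(OCc2ccccc2)c(OC)c1 | intermediate
4 | methyl (4R)-4-[4-(benzyloxy)-3-methoxyphenyl]-4-[(tert-butyldimethylsilyl)oxy]but-2-ynoate | COC(=O)C#C[C@H](O[Si](C)(C)C(C)(C)C)c1ccc(OCc2ccccc2)c(OC)c1 | intermediate
5 | methyl (2E,4S)-4-[4-(benzyloxy)-3-methoxyphenyl]-4-[(tert-butyldimethylsilyl)oxy]-2-(tributylstannyl)but-2-enoate | COC(=O)/C([Sn](CCCC)(CCCC)CCCC)=C\[C@H](O[Si](C)(C)C(C)(C)C)c1ccc(OCc2ccccc2)c(OC)c1 | intermediate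
6 | methyl (2E,4S)-4-[4-(benzyloxy)-3-methoxyphenyl]-4-[(tert-butyldimethylsilyl)oxy]-2-iodobut-2-enoate | COC(=O)/C(I)=C\[C@H](O[Si](C)(C)C(C)(C)C)c1ccc(OCc2ccccc2)c(OC)c1 | intermediate
7 | [4-(benzyloxy)-3-methoxyphenyl]boronic acid | OB(O)c1ccc(OCc2ccccc2)c(OC)c1 | starting material
8 | methyl (2Z,4S)-2,4-bis[4-(benzyloxy)-3-methoxyphenyl]-4-[(tert-butyldimethylsilyl)oxy]but-2-enoate | COC(=O)/C(c1ccc(OCc2ccccc2)c(OC)c1)=C\[C@H](O[Si](C)(C)C(C)(C)C)c1ccc(OCc2ccccc2)c(OC)c1 | intermediate
9 | methyl glycolate (methyl 2-hydroxyacetate) | COC(=O)CO | starting material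
10 | methyl (3S,4R)-2,4-bis[4-(benzyloxy)-3-methoxyphenyl]-4-[(tert-butyldimethylsilyl)oxy]-3-(2-methoxy-2-oxoethoxy)butanoate (C2 epimers) | COC(=O)C(c1ccc(OCc2ccccc2)c(OC)c1)[C@H](OCC(=O)OC)[C@H](O[Si](C)(C)C(C)(C)C)c1ccc(OCc2ccccc2)c(OC)c1 | intermediate
11 | methyl (5S)-4-[4-(benzyloxy)-3-methoxyphenyl]-5-{(R)-[4-(benzyloxy)-3-methoxyphenyl][(tert-butyldimethylsilyl)oxy]methyl}-3-oxooxolane-2-carboxylate (C2/C4 epimer mixture) | COc1cc(C2[C@@H]([C@H](O[Si](C)(C)C(C)(C)C)c3ccc(OCc4ccccc4)c(OC)c3)OC(C(=O)OC)C2=O)ccc1OCc1ccccc1 | intermediate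
12 | (4R,5S)-4-[4-(benzyloxy)-3-methoxyphenyl]-5-{(R)-[4-(benzyloxy)-3-methoxyphenyl][(tert-butyldimethylsilyl)oxy]methyl}oxolan-3-one | COc1cc([C@@H]2[C@@H]([C@H](O[Si](C)(C)C(C)(C)C)c3ccc(OCc4ccccc4)c(OC)c3)OCC2=O)ccc1OCc1ccccc1 | intermediate
13 | (5S)-4-[4-(benzyloxy)-3-methoxyphenyl]-5-{(R)-[4-(benzyloxy)-3-methoxyphenyl][(tert-butyldimethylsilyl)oxy]methyl}-2,5-dihydrofuran-3-yl acetate | COc1cc(C2=C(OC(C)=O)CO[C@@H]2[C@H](O[Si](C)(C)C(C)(C)C)c2ccc(OCc3ccccc3)c(OC)c2)ccc1OCc1ccccc1 | intermediate
14 | (3S,4R,5S)-4-(4-hydroxy-3-methoxyphenyl)-5-{(R)-[(tert-butyldimethylsilyl)oxy](4-hydroxy-3-methoxyphenyl)methyl}oxolan-3-yl acetate | COc1cc([C@H]2[C@@H]([C@H](O[Si](C)(C)C(C)(C)C)c3ccc(O)c(OC)c3)OC[C@H]2OC(C)=O)ccc1O | intermediate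
15 | (3S,4R,5S)-4-(4-hydroxy-3-methoxyphenyl)-5-{(R)-[(tert-butyldimethylsilyl)oxy](4-hydroxy-3-methoxyphenyl)methyl}oxolan-3-ol | COc1cc([C@H]2[C@@H]([C@H](O[Si](C)(C)C(C)(C)C)c3ccc(O)c(OC)c3)OC[C@H]2O)ccc1O | intermediate
16 | (3S,4R,5S)-4-(4-hydroxy-3-methoxyphenyl)-5-[(R)-hydroxy(4-hydroxy-3-methoxyphenyl)methyl]oxolan-3-ol | COc1cc([C@H]2[C@@H]([C@H](O)c3ccc(O)c(OC)c3)OC[C@H]2O)ccc1O | target

Total step count: 10
Longest linear sequence: 10 steps (1 to 16; compounds 2, 7 and 9 are purchased)

**Steps most likely to fail**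

Step 5. What may go wrong is a reversible alkoxide addition with low facial bias at C5, or γ-deprotonation of the enoate (dienolate formation and loss of 8) ahead of conjugate addition. The fallback sets out from 8 and makes the two C–O bonds separately. Copper-catalysed conjugate borylation (B2pin2, CuCl, NaOt-Bu, a chiral bisphosphine chosen in a match/mismatch screen, MeOH, THF) should give methyl (3S,4S)-2,4-bis(ArBn)-4-(TBS-oxy)-3-(4,4,5,5-tetramethyl-1,3,2-dioxaborolan-2-yl)butanoate F1. Oxidation with NaBO3·4H2O in THF/H2O converts the C–B bond with retention into the β-hydroxy ester methyl (3S,4R)-2,4-bis(ArBn)-4-(TBS-oxy)-3-hydroxybutanoate F2. O–H insertion of methyl diazoacetate catalysed by Rh2(OAc)4 in CH2Cl2 then gives diester 10, now isolated, where the fallback comes back to the route; NaH in THF closes 10 to 11.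

Step 8. What may go wrong is slow hydrogen uptake at the tetrasubstituted enol acetate, with competing hydrogenolysis of the allylic ring C–O bond or of the vinylic acetate, or erosion of facial selectivity. The fallback sets out from 12 and uses kinetic protonation instead of hydrogenation. The potassium enolate (KN(SiMe3)2, THF, −78 °C) is protonated on the face opposite the C5 substituent by a hindered phenol (2,6-di-tert-butylphenol), which should give the less stable cis ketone (4S,5S)-4-ArBn-5-[(R)-ArBn(TBS-oxy)methyl]oxolan-3-one F3. This is reduced in the same flask at −78 °C with LiBH(s-Bu)3 from the open face to the all-cis alcohol (3S,4R,5S)-4-ArBn-5-[(R)-ArBn(TBS-oxy)methyl]oxolan-3-ol F4. Hydrogenolysis of the two benzyl ethers (H2, 1 atm, Pd/C, EtOAc) returns to the route at 15.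

Step 1. What may go wrong is insufficient enantioselectivity, or the wrong sense of induction, with the electron-rich aldehyde. The fallback sets out from 1 and 2 and sets the carbinol by reagent-controlled reduction. Addition of the lithium acetylide of 2 (LiN(SiMe3)2, THF, −78 °C) to 1 gives racemic methyl 4-ArBn-4-hydroxybut-2-ynoate F5. Oxidation with MnO2 in CH2Cl2 gives the ynone methyl 4-ArBn-4-oxobut-2-ynoate F6. Reduction with (R)-Alpine-Borane (B-isopinocampheyl-9-borabicyclo[3.3.1]nonane from (+)-α-pinene, THF, rt), in which the alkyne acts as the small group, should return the (R)-carbinol 3.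

**Further compounds**
F1 | step 5 | methyl (3S,4S)-2,4-bis[4-(benzyloxy)-3-methoxyphenyl]-4-[(tert-butyldimethylsilyl)oxy]-3-(4,4,5,5-tetramethyl-1,3,2-dioxaborolan-2-yl)butanoate (C2 epimers) | COC(=O)C(c1ccc(OCc2ccccc2)c(OC)c1)[C@H](B1OC(C)(C)C(C)(C)O1)[C@H](O[Si](C)(C)C(C)(C)C)c1ccc(OCc2ccccc2)c(OC)c1
F2 | step 5 | methyl (3S,4R)-2,4-bis[4-(benzyloxy)-3-methoxyphenyl]-4-[(tert-butyldimethylsilyl)oxy]-3-hydroxybutanoate (C2 epimers) | COC(=O)C(c1ccc(OCc2ccccc2)c(OC)c1)[C@H](O)[C@H](O[Si](C)(C)C(C)(C)C)c1ccc(OCc2ccccc2)c(OC)c1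
F3 | step 8 | (4S,5S)-4-[4-(benzyloxy)-3-methoxyphenyl]-5-{(R)-[4-(benzyloxy)-3-methoxyphenyl][(tert-butyldimethylsilyl)oxy]methyl}oxolan-3-one | COc1cc([C@H]2[C@@H]([C@H](O[Si](C)(C)C(C)(C)C)c3ccc(OCc4ccccc4)c(OC)c3)OCC2=O)ccc1OCc1ccccc1
F4 | step 8 | (3S,4R,5S)-4-[4-(benzyloxy)-3-methoxyphenyl]-5-{(R)-[4-(benzyloxy)-3-methoxyphenyl][(tert-butyldimethylsilyl)oxy]methyl}oxolan-3-ol | COc1cc([C@H]2[C@@H]([C@H](O[Si](C)(C)C(C)(C)C)c3ccc(OCc4ccccc4)c(OC)c3)OC[C@H]2O)ccc1OCc1ccccc1
F5 | step 1 | methyl 4-[4-(benzyloxy)-3-methoxyphenyl]-4-hydroxybut-2-ynoate (racemic) | COC(=O)C#CC(O)c1ccc(OCc2ccccc2)c(OC)c1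
F6 | step 1 | methyl 4-[4-(benzyloxy)-3-methoxyphenyl]-4-oxobut-2-ynoate | COC(=O)C#CC(=O)c1ccc(OCc2ccccc2)c(OC)c1
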